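**Retrosynthetic overview**

- Erycibenin A ⇐ its 7,4'-di-O-benzyl ether by hydrogenolysis; rings A, B and C are bought intact as genistein, so no ring of the target is formed in the route.
- The (2S)-2,3-dihydroxy-3-methylbutyl chain ⇐ the (E)-3-hydroxy-3-methylbut-1-enyl chain by a net enantioselective anti-Markovnikov hydration: chiral-dioxirane epoxidation sets the carbinol centre, then reductive opening of the benzylic C–O bond through an ortho-quinone methide.
- The C6–alkenyl bond ⇐ the C6 iodide plus 2-methylbut-3-en-2-ol (Heck); the C6 iodide ⇐ iodination ortho to the free 5-OH; the dibenzyl ether ⇐ genistein.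
- The only ring made is a transient oxirane, formed and opened in the same step.

Assumption: genistein is accepted as an achiral commercial starting material, and the target centre read from the SMILES is S at C2 of the side chain.

**Route**

Step 1
Reactants: 1 genistein; 2 benzyl bromide
Product: 3 7-(benzyloxy)-3-[4-(benzyloxy)phenyl]-5-hydroxy-4H-chromen-4-one
Conditions: BnBr (2.2 equiv), K2CO3 (2.5 equiv), acetone, reflux, 6 h
Reagents that add atoms: benzyl bromide, BrCc1ccccc1
Why: Williamson ether synthesis in which K2CO3 deprotonates the acidic 7-OH and 4'-OH while the 5-OH, hydrogen-bonded to the C4 carbonyl, is not alkylated under these mild conditions, so it stays free as the directing group for step 2 and the relay group for step 4; no stereocenter is involved.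

Step 2
Reactants: 3 7-(benzyloxy)-3-[4-(benzyloxy)phenyl]-5-hydroxy-4H-chromen-4-one; 4 N-iodosuccinimide
Product: 5 7-(benzyloxy)-3-[4-(benzyloxy)phenyl]-5-hydroxy-6-iodo-4H-chromen-4-one
Conditions: NIS (1.05 equiv), DMF, rt, dark, 12 h
Reagents that add atoms: N-iodosuccinimide, O=C1CCC(=O)N1I
Why: Electrophilic aromatic iodination in which, with 5-OH free and 7-O alkylated, neutral NIS is expected to iodinate ring A ortho to the chelated phenol at C6 (the selectivity I recall for 5-hydroxy-7-alkoxy flavonoids, whereas 5-O-alkylated substrates go to C8), and the benzyloxyphenyl ring B is not activated enough to react without acid; no stereocenter is involved.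

Step 3
Reactants: 5 7-(benzyloxy)-3-[4-(benzyloxy)phenyl]-5-hydroxy-6-iodo-4H-chromen-4-one; 6 2-methylbut-3-en-2-ol
Product: 7 7-(benzyloxy)-3-[4-(benzyloxy)phenyl]-5-hydroxy-6-[(E)-3-hydroxy-3-methylbut-1-en-1-yl]-4H-chromen-4-one
Conditions: Pd(OAc)2 (10 mol%), P(o-tol)3 (20 mol%), Et3N (3 equiv), 6 (5 equiv), DMF, 90 °C, 12 h
Reagents that add atoms: 2-methylbut-3-en-2-ol, C=CC(C)(C)O
Why: Mizoroki–Heck reaction in which zerovalent palladium formed in situ adds oxidatively to the C–I bond, the terminal alkene inserts with the aryl group at its CH2 end, and syn β-hydride elimination can only give the conjugated (E)-alkene because the carbinol carbon carries no hydrogen; the basic medium keeps the ortho-hydroxy allylic alcohol from cyclising to a chromene.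

Step 4
Reactants: 7 7-(benzyloxy)-3-[4-(benzyloxy)phenyl]-5-hydroxy-6-[(E)-3-hydroxy-3-methylbut-1-en-1-yl]-4H-chromen-4-one; 8 potassium peroxymonosulfate; 9 diethyl 2,6-dimethyl-1,4-dihydropyridine-3,5-dicarboxylate (Hantzsch ester)
Product: 12 7-(benzyloxy)-3-[4-(benzyloxy)phenyl]-6-[(2S)-2,3-dihydroxy-3-methylbutyl]-5-hydroxy-4H-chromen-4-one, via epoxide 10 (not isolated), via ortho-quinone methide 11 (not isolated)
Conditions: (a) D-fructose-derived Shi ketone (1,2:4,5-di-O-isopropylidene-β-D-erythro-2,3-hexodiulo-2,6-pyranose, 30 mol%), KHSO5 (1.4 equiv, as 2KHSO5·KHSO4·K2SO4), K2CO3 (5.8 equiv), Bu4NHSO4 (4 mol%), Na2B4O7/Na2H2EDTA buffer (pH 10.5), MeCN/dimethoxymethane/H2O, 0 °C, 3 h; organic phase separated, dried, exchanged into CH2Cl2 without purification; (b) Hantzsch ester 9 (1.5 equiv), (PhO)2PO2H (10 mol%), CH2Cl2, 0 °C to rt; 12 recrystallised (EtOAc/heptane) to upgrade ee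
Reagents that add atoms: potassium peroxymonosulfate, [K+].[O-]S(=O)(=O)OO
Why: Proposed new method: a metal-free, organocatalytic enantioselective anti-Markovnikov hydration of an ortho-hydroxystyrene run as one telescoped operation, in which the chiral dioxirane from the D-fructose-derived ketone and KHSO5 epoxidises the trans-alkene through the usual spiro transition state (the same face as in the (R,R)-selective epoxidation of trans-β-methylstyrene, which here reads (2R,3S) because CMe2OH outranks the benzylic carbon) and so sets the carbinol centre as S in 10, after which diphenyl phosphate opens the benzylic C–O bond with push from the free chelated 5-OH and the 7-benzyloxy group to give ortho-quinone methide 11, and the Hantzsch ester delivers hydride to its exocyclic methine carbon, restoring ring A without touching the C–O bond at the stereocenter, so S is carried into 12 (any 10 already opened by water to the benzylic triol funnels through the same quinone methide); the closest known reaction types are the Shi epoxidation of trans-alkenes and allylic alcohols and the Brønsted acid-catalysed Hantzsch ester reduction of ortho-quinone methides generated from ortho-hydroxybenzyl alcohols, which to my knowledge have not been joined, nor has an aryl epoxide served as the quinone methide precursor.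

Step 5
Reactants: 12 7-(benzyloxy)-3-[4-(benzyloxy)phenyl]-6-[(2S)-2,3-dihydroxy-3-methylbutyl]-5-hydroxy-4H-chromen-4-one
Product: 13 erycibenin A, 6-[(2S)-2,3-dihydroxy-3-methylbutyl]-5,7-dihydroxy-3-(4-hydroxyphenyl)-4H-chromen-4-one
Conditions: H2 (1 atm), 10% Pd/C, EtOAc/MeOH (1:1), rt, 2–4 h, stopped after uptake of 2 equiv H2
Reagents that add atoms: none
Why: Catalytic hydrogenolysis of the two aryl benzyl ethers, in which the secondary carbinol is homobenzylic and the tertiary one aliphatic so neither C–O bond is cleaved and the S centre is untouched, while the vinylogous-ester C2=C3 bond of ring C is reduced much more slowly than the O-benzyl groups.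

**Compound list**

1 | genistein, 5,7-dihydroxy-3-(4-hydroxyphenyl)-4H-chromen-4-one | O=c1c(-c2ccc(O)cc2)coc2cc(O)cc(O)c12 | starting material
2 | benzyl bromide | BrCc1ccccc1 | starting material
3 | 7-(benzyloxy)-3-[4-(benzyloxy)phenyl]-5-hydroxy-4H-chromen-4-one | O=c1c(-c2ccc(OCc3ccccc3)cc2)coc2cc(OCc3ccccc3)cc(O)c12 | intermediate
4 | N-iodosuccinimide | O=C1CCC(=O)N1I | starting material
5 | 7-(benzyloxy)-3-[4-(benzyloxy)phenyl]-5-hydroxy-6-iodo-4H-chromen-4-one | O=c1c(-c2ccc(OCc3ccccc3)cc2)coc2cc(OCc3ccccc3)c(I)c(O)c12 | intermediate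
6 | 2-methylbut-3-en-2-ol | C=CC(C)(C)O | starting material
7 | 7-(benzyloxy)-3-[4-(benzyloxy)phenyl]-5-hydroxy-6-[(E)-3-hydroxy-3-methylbut-1-en-1-yl]-4H-chromen-4-one | CC(C)(O)/C=C/c1c(OCc2ccccc2)cc2occ(-c3ccc(OCc4ccccc4)cc3)c(=O)c2c1O | intermediate
8 | potassium peroxymonosulfate, KHSO5 | [K+].[O-]S(=O)(=O)OO | starting material
9 | diethyl 2,6-dimethyl-1,4-dihydropyridine-3,5-dicarboxylate (Hantzsch ester) | CCOC(=O)C1=C(C)NC(C)=C(C(=O)OCC)C1 | starting material
10 | 7-(benzyloxy)-3-[4-(benzyloxy)phenyl]-5-hydroxy-6-[(2R,3S)-3-(2-hydroxypropan-2-yl)oxiran-2-yl]-4H-chromen-4-one (trans-epoxide) | CC(C)(O)[C@H]1O[C@@H]1c5c(OCc2ccccc2)cc2occ(-c3ccc(OCc4ccccc4)cc3)c(=O)c2c5O | intermediate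
11 | 7-(benzyloxy)-3-[4-(benzyloxy)phenyl]-6-[(2S)-2,3-dihydroxy-3-methylbutylidene]-4H-chromene-4,5(6H)-dione (ortho-quinone methide) | CC(C)(O)[C@@H](O)C=C1C(=O)C2=C(C=C1OCc3ccccc3)OC=C(c4ccc(OCc5ccccc5)cc4)C2=O | intermediate
12 | 7-(benzyloxy)-3-[4-(benzyloxy)phenyl]-6-[(2S)-2,3-dihydroxy-3-methylbutyl]-5-hydroxy-4H-chromen-4-one | CC(C)(O)[C@@H](O)Cc1c(OCc2ccccc2)cc2occ(-c3ccc(OCc4ccccc4)cc3)c(=O)c2c1O | intermediate
13 | erycibenin A, 6-[(2S)-2,3-dihydroxy-3-methylbutyl]-5,7-dihydroxy-3-(4-hydroxyphenyl)-4H-chromen-4-one | CC(C)(O)[C@@H](O)Cc1c(O)cc2occ(-c3ccc(O)cc3)c(=O)c2c1O | target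

**Step count and risks**

Total step count: 5. Longest linear sequence: 5 steps (1 to 13).

The three steps most likely to fail are steps 4, 3 and 2.

The first risk is step 4, the proposed new step. The free 5-OH may be oxidised by the dioxirane, the dioxirane may attack the C2=C3 bond of ring C, or acid treatment of epoxide 10 may give the benzyl ketone by hydride shift instead of the quinone methide. The fallback uses known chemistry only and sets out from 7. The 5-OH is benzylated (BnBr, Cs2CO3, DMF, 60 °C) to 5,7-bis(benzyloxy)-3-[4-(benzyloxy)phenyl]-6-[(E)-3-hydroxy-3-methylbut-1-en-1-yl]-4H-chromen-4-one F1. This fully protected trans-styrene is epoxidised under the same Shi ketone/KHSO5 conditions to 5,7-bis(benzyloxy)-3-[4-(benzyloxy)phenyl]-6-[(2R,3S)-3-(2-hydroxypropan-2-yl)oxiran-2-yl]-4H-chromen-4-one F2, which is isolated on Et3N-deactivated silica. Hydrogenolysis (H2, 10% Pd/C, EtOAc/MeOH, rt) then cleaves the benzylic C–O bond of the epoxide and all three benzyl ethers together, with the carbinol centre retained. The fallback comes back to the route at target 13, with three steps in place of steps 4 and 5.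

The second risk is step 3. The aryl iodide is flanked by two oxygen substituents, is electron-rich and carries a free phenol, so alkene insertion may be slow and protodeiodination may compete. The fallback sets out from 5 and comes back at 7. It is a Suzuki–Miyaura coupling with commercial (E)-2-methyl-4-(4,4,5,5-tetramethyl-1,3,2-dioxaborolan-2-yl)but-3-en-2-ol (PdCl2(dppf), K3PO4, dioxane/H2O, 80 °C). The alkene geometry is already fixed in the boronate, and transmetalation replaces the hindered insertion step. This fallback makes no compound outside the compound list (F0).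

The third risk is step 2. Iodination may give some C8 iodide or the 6,8-diiodide. The fallback avoids halogenation, sets out from 3 and comes back at 7. The 5-OH is allylated (allyl bromide, K2CO3, DMF, 70 °C) to 5-(allyloxy)-7-(benzyloxy)-3-[4-(benzyloxy)phenyl]-4H-chromen-4-one F3. Aromatic Claisen rearrangement (N,N-diethylaniline, 190 °C) can deliver the allyl group only to C6, because the other ortho position C4a is a ring-fusion carbon, and gives 6-allyl-7-(benzyloxy)-3-[4-(benzyloxy)phenyl]-5-hydroxy-4H-chromen-4-one F4. Alkene isomerisation ([RuClH(CO)(PPh3)3], toluene, 80 °C) gives 7-(benzyloxy)-3-[4-(benzyloxy)phenyl]-5-hydroxy-6-[(E)-prop-1-en-1-yl]-4H-chromen-4-one F5. Cross-metathesis of F5 with 6 (second-generation Hoveyda–Grubbs catalyst, CH2Cl2, 40 °C) gives 7.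

**Further compounds**

F1 | step 4 | 5,7-bis(benzyloxy)-3-[4-(benzyloxy)phenyl]-6-[(E)-3-hydroxy-3-methylbut-1-en-1-yl]-4H-chromen-4-one | CC(C)(O)/C=C/c1c(OCc2ccccc2)cc2occ(-c3ccc(OCc4ccccc4)cc3)c(=O)c2c1OCc1ccccc1
F2 | step 4 | 5,7-bis(benzyloxy)-3-[4-(benzyloxy)phenyl]-6-[(2R,3S)-3-(2-hydroxypropan-2-yl)oxiran-2-yl]-4H-chromen-4-one | CC(C)(O)[C@H]1O[C@@H]1c5c(OCc2ccccc2)cc2occ(-c3ccc(OCc4ccccc4)cc3)c(=O)c2c5OCc6ccccc6
F0 | step 3 | none | none
F3 | step 2 | 5-(allyloxy)-7-(benzyloxy)-3-[4-(benzyloxy)phenyl]-4H-chromen-4-one | C=CCOc1cc(OCc2ccccc2)cc2occ(-c3ccc(OCc4ccccc4)cc3)c(=O)c12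
F4 | step 2 | 6-allyl-7-(benzyloxy)-3-[4-(benzyloxy)phenyl]-5-hydroxy-4H-chromen-4-one | C=CCc1c(OCc2ccccc2)cc2occ(-c3ccc(OCc4ccccc4)cc3)c(=O)c2c1O
F5 | step 2 | 7-(benzyloxy)-3-[4-(benzyloxy)phenyl]-5-hydroxy-6-[(E)-prop-1-en-1-yl]-4H-chromen-4-one | C/C=C/c1c(OCc2ccccc2)cc2occ(-c3ccc(OCc4ccccc4)cc3)c(=O)c2c1O
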